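## Retrosynthetic overview

- Numbering: ring A is C1 (butyryl), C2 (OH), C3 (CH3), C4 (OH), C5 (CH2 bridge), C6 (OH); ring B is C1' (bridge), C2' (OH), C3' (CH3), C4' (OCH3), C5' (butyryl), C6' (OH).
- Last bond: C1–C(=O) of ring A, by Friedel–Crafts butyrylation of the debenzylated diarylmethane, in which C1 is the only aromatic C–H.
- Key disconnection: ring B is cut at C1'–C2' and C5'–C6'. The run C2'(O)–C3'(CH3)–C4'(OCH3)–C5'–C(=O)C3H7 is the C2–C3–C4–C5–C6 backbone of 4-methoxy-3-methyl-6-propyl-2-pyranone. The one O-methyl of the target, on the oxygen wedged between the C-methyl and the chelating butyryl group, therefore arrives inside the heterocycle; C1' and C6' are the α-carbon and the carbonyl carbon of a ring A 3-arylpropanoate.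
- Precursors: the ester from 2-methylphloroglucinol (formylation, tribenzylation, Horner–Wadsworth–Emmons olefination, conjugate reduction); the pyranone from the dianion of ethyl 2-methylacetoacetate and ethyl butyrate (acylation, lactonisation, O-methylation).
- Ring order: ring A is bought as an arene; the pyranone ring is made in step 6 and recast as carbocyclic ring B in step 8.

Key step: step 8

Assumption: the four starting materials are bought; anions preformed with a stoichiometric base and the iminium salt of step 1 are numbered as intermediates that are not isolated.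

## Route

Step 1
Reactants: 1 2-methylphloroglucinol
Product: 3 2,4,6-trihydroxy-3-methylbenzaldehyde, via aryl iminium chloride 2 (not isolated)
Conditions: POCl3, DMF, EtOAc, 0 °C → rt; then H2O, 60 °C
Reagents that add atoms: N,N-dimethylformamide, CN(C)C=O; water, O
Why: Vilsmeier–Haack formylation: the chloroiminium ion attacks one of the two equivalent free carbons of the triol, so only one regioisomer can form, and the iminium salt is hydrolysed on warming with water.

Step 2
Reactants: 3 2,4,6-trihydroxy-3-methylbenzaldehyde
Product: 4 2,4,6-tris(benzyloxy)-3-methylbenzaldehyde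
Conditions: BnBr (excess), K2CO3, DMF, 70 °C
Reagents that add atoms: benzyl bromide, BrCc1ccccc1
Why: Williamson etherification: the formyl group pulls electron density from the ring carbon so that the phenoxides should react at oxygen, and excess bromide at 70 °C should also etherify the two hydroxyls that are hydrogen-bonded to the aldehyde.

Step 3
Reactants: 4 2,4,6-tris(benzyloxy)-3-methylbenzaldehyde; 5 trimethyl phosphonoacetate
Product: 7 methyl (E)-3-[2,4,6-tris(benzyloxy)-3-methylphenyl]prop-2-enoate, via sodium phosphonate carbanion 6 (not isolated)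
Conditions: NaH, THF, 0 °C; then 4, 0 °C → reflux
Reagents that add atoms: none
Why: Horner–Wadsworth–Emmons olefination: the stabilised phosphonate carbanion adds to the non-enolisable aldehyde and syn-elimination of phosphate gives the E-acrylate, whose geometry is of no consequence because the double bond is reduced next.

Step 4
Reactants: 7 methyl (E)-3-[2,4,6-tris(benzyloxy)-3-methylphenyl]prop-2-enoate
Product: 8 methyl 3-[2,4,6-tris(benzyloxy)-3-methylphenyl]propanoate
Conditions: Mg turnings, MeOH/THF, 0 °C → rt
Reagents that add atoms: none
Why: Dissolving-metal conjugate reduction of an aryl acrylate by single-electron transfer from Mg in methanol, chosen because it leaves benzyl aryl ethers intact where catalytic hydrogenation would not.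

Step 5
Reactants: 9 ethyl 2-methylacetoacetate; 10 ethyl butyrate
Product: 12 ethyl 2-methyl-3,5-dioxooctanoate, via sodium lithium dianion 11 (not isolated)
Conditions: 9 (2 equiv), NaH then n-BuLi, THF, 0 °C; then 10 (1 equiv), 0 °C → rt; aq. HCl
Reagents that add atoms: none
Why: Acylation of a β-keto ester dianion: the terminal carbanion is the more basic and more nucleophilic site and should attack the ester, while the second equivalent of dianion takes up the acidic C4 proton of the product and so prevents further reaction.

Step 6
Reactants: 12 ethyl 2-methyl-3,5-dioxooctanoate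
Product: 13 4-hydroxy-3-methyl-6-propyl-2H-pyran-2-one
Conditions: DBU, toluene, reflux; aq. HCl
Reagents that add atoms: none
Why: Lactonisation (intramolecular transesterification): the C5 enol oxygen attacks the ethyl ester in a 6-exo-trig acyl substitution and loss of ethanol gives the conjugated 4-hydroxy-2-pyranone.

Step 7
Reactants: 13 4-hydroxy-3-methyl-6-propyl-2H-pyran-2-one
Product: 14 4-methoxy-3-methyl-6-propyl-2H-pyran-2-one
Conditions: Me2SO4, K2CO3, acetone, reflux
Reagents that add atoms: dimethyl sulfate, COS(=O)(=O)OC
Why: O-alkylation of a 4-hydroxy-2-pyranone with a hard methylating agent and K2CO3 in acetone is the standard way to the 4-methoxy-2-pyranone, the 2-methoxy-4-pyranone being the minor, separable isomer.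

Step 8
Reactants: 8 methyl 3-[2,4,6-tris(benzyloxy)-3-methylphenyl]propanoate; 14 4-methoxy-3-methyl-6-propyl-2H-pyran-2-one
Product: 17 1-[2,4-dihydroxy-6-methoxy-5-methyl-3-{[2,4,6-tris(benzyloxy)-3-methylphenyl]methyl}phenyl]butan-1-one, via lithium ester enolate 15 (not isolated), via ring-opened keto ester enolate 16 (not isolated)
Conditions: 8 (slight excess over base), LiN(i-Pr)2, THF, −78 °C; then 14, −78 → 0 °C; then NaOMe, MeOH, 0 → 50 °C; aq. HCl
Reagents that add atoms: none
Why: Proposed new method: enolate 15 should add through its α-carbon (the future C1') to the lactone carbonyl of 14 (C1'–C2'), the tetrahedral alkoxide should expel the ring oxygen as the enolate of the future butyryl ketone to give open chain 16, and C5' of 16 should then attack the methyl ester (C5'–C6') with loss of methoxide and enolise to the arene as the thermodynamic sink, the methoxide stage supplying the equilibrating protic base in which triketo esters close in the Claisen sense. The closest known reactions are the carbanion-induced ring transformations of 2-pyranones into benzenes, the tandem addition and Claisen closure of ortho-toluate anions on 4-methoxy-2-pyranones, and the base-mediated Claisen cyclisation of 3,5,7-triketo esters to acylphloroglucinols, but acyl substitution at a pyranone carbonyl by an ester enolate followed by reclosure onto that same ester has not been shown. Ring B closes in a 6-(enolexo)-exo-trig mode, and the C3'=C4' geometry inherited from the heterocycle holds C5' and the ester carbon within reach. No stereocentre is left, because the only one formed (C1' of 16) is erased on aromatisation. The step needs attack at the carbonyl instead of at C4 or C6 and no proton transfer from the propyl α-CH2 to 15; the hard lithium enolate at −78 °C, the absence of free amide base, the C3 methyl and C4 methoxy groups that hinder and deactivate C4, and the propyl group on C6 should secure this. The enol methyl ether is never unmasked, so C4' alone ends as OCH3, and the competing aldol closure from C1' onto the propyl ketone cannot aromatise because C1' carries the arylmethyl group.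

Step 9
Reactants: 17 1-[2,4-dihydroxy-6-methoxy-5-methyl-3-{[2,4,6-tris(benzyloxy)-3-methylphenyl]methyl}phenyl]butan-1-one
Product: 18 1-{2,4-dihydroxy-6-methoxy-5-methyl-3-[(2,4,6-trihydroxy-3-methylphenyl)methyl]phenyl}butan-1-one
Conditions: H2 (1 atm), 10% Pd/C, EtOAc/MeOH, rt; product kept under argon
Reagents that add atoms: none
Why: Catalytic hydrogenolysis of benzyl aryl ethers; at 1 atm and room temperature the hydrogen-bonded aryl ketone, the methyl ether and the diarylmethane C–C bonds should not be touched.

Step 10
Reactants: 18 1-{2,4-dihydroxy-6-methoxy-5-methyl-3-[(2,4,6-trihydroxy-3-methylphenyl)methyl]phenyl}butan-1-one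
Product: 19 1-{3-[(3-butanoyl-2,4,6-trihydroxy-5-methylphenyl)methyl]-2,4-dihydroxy-6-methoxy-5-methylphenyl}butan-1-one (target)
Conditions: butyric acid, BF3·OEt2, argon, 70 °C; then H2O
Reagents that add atoms: butanoic acid, CCCC(=O)O
Why: Friedel–Crafts acylation with the carboxylic acid and BF3·OEt2, the standard acylphloroglucinol synthesis: C1 of ring A is the only aromatic C–H in 18 and lies between two hydroxyls on the more electron-rich ring, ring B has no free position, and BF3 does not cleave the aryl methyl ether.

## Compound list

1 | 2-methylphloroglucinol (2-methylbenzene-1,3,5-triol) | Cc1c(O)cc(O)cc1O | starting material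
2 | dimethyl[(2,4,6-trihydroxy-3-methylphenyl)methylidene]ammonium chloride (not isolated) | C[N+](C)=Cc1c(O)cc(O)c(C)c1O.[Cl-] | intermediate
3 | 2,4,6-trihydroxy-3-methylbenzaldehyde | O=Cc1c(O)cc(O)c(C)c1O | intermediate
4 | 2,4,6-tris(benzyloxy)-3-methylbenzaldehyde | O=Cc1c(OCc2ccccc2)cc(OCc2ccccc2)c(C)c1OCc1ccccc1 | intermediate
5 | trimethyl phosphonoacetate | COC(=O)CP(=O)(OC)OC | starting material
6 | sodium salt of trimethyl phosphonoacetate (not isolated) | [Na+].COC(=O)[CH-]P(=O)(OC)OC | intermediate
7 | methyl (E)-3-[2,4,6-tris(benzyloxy)-3-methylphenyl]prop-2-enoate | COC(=O)/C=C/c1c(OCc2ccccc2)cc(OCc2ccccc2)c(C)c1OCc1ccccc1 | intermediate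
8 | methyl 3-[2,4,6-tris(benzyloxy)-3-methylphenyl]propanoate | COC(=O)CCc1c(OCc2ccccc2)c(C)c(OCc2ccccc2)cc1OCc1ccccc1 | intermediate
9 | ethyl 2-methylacetoacetate | CCOC(=O)C(C)C(C)=O | starting material
10 | ethyl butyrate | CCCC(=O)OCC | starting material
11 | sodium lithium dianion of ethyl 2-methylacetoacetate (not isolated) | [Na+].[Li+].C=C([O-])C(C)=C([O-])OCC | intermediate
12 | ethyl 2-methyl-3,5-dioxooctanoate | CCCC(=O)CC(=O)C(C)C(=O)OCC | intermediate
13 | 4-hydroxy-3-methyl-6-propyl-2H-pyran-2-one | CCCc1cc(O)c(C)c(=O)o1 | intermediate
14 | 4-methoxy-3-methyl-6-propyl-2H-pyran-2-one | CCCc1cc(OC)c(C)c(=O)o1 | intermediate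
15 | lithium enolate of methyl 3-[2,4,6-tris(benzyloxy)-3-methylphenyl]propanoate (not isolated) | [Li+].COC([O-])=CCc1c(OCc2ccccc2)c(C)c(OCc2ccccc2)cc1OCc1ccccc1 | intermediate
16 | lithium enolate of methyl (4E)-5-methoxy-4-methyl-3,7-dioxo-2-{[2,4,6-tris(benzyloxy)-3-methylphenyl]methyl}dec-4-enoate (not isolated) | [Li+].[O-]/C(CCC)=C\C(OC)=C(C)/C(=O)C(Cc1c(OCc2ccccc2)c(C)c(OCc2ccccc2)cc1OCc1ccccc1)C(=O)OC | intermediate
17 | 1-[2,4-dihydroxy-6-methoxy-5-methyl-3-{[2,4,6-tris(benzyloxy)-3-methylphenyl]methyl}phenyl]butan-1-one | CCCC(=O)c1c(OC)c(C)c(O)c(Cc2c(OCc3ccccc3)c(C)c(OCc3ccccc3)cc2OCc2ccccc2)c1O | intermediate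
18 | 1-{2,4-dihydroxy-6-methoxy-5-methyl-3-[(2,4,6-trihydroxy-3-methylphenyl)methyl]phenyl}butan-1-one | CCCC(=O)c1c(OC)c(C)c(O)c(Cc2c(O)c(C)c(O)cc2O)c1O | intermediate
19 | 1-{3-[(3-butanoyl-2,4,6-trihydroxy-5-methylphenyl)methyl]-2,4-dihydroxy-6-methoxy-5-methylphenyl}butan-1-one | CCCC(=O)c1c(O)c(C)c(O)c(Cc2c(O)c(C)c(OC)c(C(=O)CCC)c2O)c1O | target

## Step count and risks

Total steps: 10. Longest linear sequence: 7 (steps 1, 2, 3, 4, 8, 9, 10); the pyranone branch (steps 5 to 7) joins at step 8.

**1. Step 8 (proposed new method).** Three processes may defeat it: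
- proton transfer from the propyl α-CH2 of 14 to enolate 15, which would return both partners unchanged;
- conjugate attack of 15 at C4 or C6 of the pyranone in place of the carbonyl;
- stalling at open chain 16, with retro-Claisen cleavage under methoxide instead of ring closure.

Fallback, known chemistry only, setting out from 1 and coming back to the route at 19. It joins two separately made rings through the methylene bridge and gives up the pyranone logic.
- 1 is butyrylated (butyric acid, BF3·OEt2, 70 °C) at one of its two equivalent carbons to 1-(2,4,6-trihydroxy-3-methylphenyl)butan-1-one F1.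
- One portion of F1 is benzylated (BnBr 2 equiv, K2CO3, acetone, reflux) at the para hydroxyl and the less hindered ortho hydroxyl to 1-[4,6-bis(benzyloxy)-2-hydroxy-3-methylphenyl]butan-1-one F2. This leaves free the chelated hydroxyl between the C-methyl and the ketone; the regioisomer would be removed by chromatography.
- That hydroxyl is methylated (MeI, Cs2CO3, DMF, 50 °C) to 1-[4,6-bis(benzyloxy)-2-methoxy-3-methylphenyl]butan-1-one F3.
- Hydrogenolysis (H2, Pd/C, EtOAc) gives the ring B monomer 1-(4,6-dihydroxy-2-methoxy-3-methylphenyl)butan-1-one F4.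
- The other portion of F1 is aminomethylated at its only free carbon (dimethylmethylideneammonium iodide, MeCN, rt) to the Mannich base 1-{3-[(dimethylamino)methyl]-2,4,6-trihydroxy-5-methylphenyl}butan-1-one F5.
- Heating F5 with F4 in 1,4-dioxane at reflux should expel dimethylamine and give the ortho-quinone methide of ring A, which is trapped at C1', the only free carbon of F4, to give 19.

**2. Step 10.** The strong Lewis acid at 70 °C may protonate the very electron-rich ring A at C5 and split or exchange the methylene bridge. It may also leave O-butyrates that do not undergo the Fries shift, and 18 may oxidise in air before it reacts.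

Fallback, setting out from 18 and coming back at 19: a Houben–Hoesch reaction. Butyronitrile, ZnCl2 and HCl gas in Et2O at 0 °C should deposit 1-{3-[(3-butanoyl-2,6-dihydroxy-4-methoxy-5-methylphenyl)methyl]-2,4,6-trihydroxy-5-methylphenyl}butan-1-iminium chloride F6. This is hydrolysed in hot water to 19. The nitrilium electrophile cannot O-acylate and the reaction runs cold.

**3. Step 2.** The ambident phenoxide may be benzylated at the free ring carbon, and the two hydroxyls chelated to the aldehyde may resist etherification.

Fallback, setting out from 1 and coming back at 4: the order of protection and formylation is reversed.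
- 1 is peracetylated (Ac2O, pyridine) to 2-methylbenzene-1,3,5-triyl triacetate F7.
- F7 is deacetylated and benzylated in one pot (BnCl, NaH, DMF, slow addition of H2O, 0 °C → rt) to 1,3,5-tris(benzyloxy)-2-methylbenzene F8. The phenoxides are released slowly in the presence of the halide, which suppresses C-alkylation.
- Vilsmeier–Haack formylation of F8 (POCl3, DMF, 0 °C → 60 °C; H2O) at one of its two equivalent carbons gives 4.

## Further compounds

F1 | step 8 | 1-(2,4,6-trihydroxy-3-methylphenyl)butan-1-one | CCCC(=O)c1c(O)cc(O)c(C)c1O
F2 | step 8 | 1-[4,6-bis(benzyloxy)-2-hydroxy-3-methylphenyl]butan-1-one | CCCC(=O)c1c(OCc2ccccc2)cc(OCc2ccccc2)c(C)c1O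
F3 | step 8 | 1-[4,6-bis(benzyloxy)-2-methoxy-3-methylphenyl]butan-1-one | CCCC(=O)c1c(OCc2ccccc2)cc(OCc2ccccc2)c(C)c1OC
F4 | step 8 | 1-(4,6-dihydroxy-2-methoxy-3-methylphenyl)butan-1-one | CCCC(=O)c1c(O)cc(O)c(C)c1OC
F5 | step 8 | 1-{3-[(dimethylamino)methyl]-2,4,6-trihydroxy-5-methylphenyl}butan-1-one | CCCC(=O)c1c(O)c(CN(C)C)c(O)c(C)c1O
F6 | step 10 | 1-{3-[(3-butanoyl-2,6-dihydroxy-4-methoxy-5-methylphenyl)methyl]-2,4,6-trihydroxy-5-methylphenyl}butan-1-iminium chloride | CCCC(=[NH2+])c1c(O)c(C)c(O)c(Cc2c(O)c(C)c(OC)c(C(=O)CCC)c2O)c1O.[Cl-]
F7 | step 2 | 2-methylbenzene-1,3,5-triyl triacetate | CC(=O)Oc1cc(OC(C)=O)c(C)c(OC(C)=O)c1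
F8 | step 2 | 1,3,5-tris(benzyloxy)-2-methylbenzene | Cc1c(OCc2ccccc2)cc(OCc2ccccc2)cc1OCc1ccccc1
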